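**Strategy.** Germacranolide numbering is used (ring C1–C10, lactone on C6/C7, esters on C8/C9, formyl C14 on C10, methyl C15 on C4). Everything rests on opening the ten-membered carbocycle at C3–C4, inside its skipped diene C10=C1–C2–C3–C4=C5 whose two olefins are cis in the ring. The key step, a one-pot hydroboration/intramolecular B-alkyl Suzuki–Miyaura coupling, turns the terminal CH2 of a C10=C1–C2=C3 diene into a C3 borane and joins it to a (Z)-C4 alkenyl iodide, closing the ring and fixing the trisubstituted C4=C5 olefin. Its precursor is a linear, stereodefined chain: trans-γ-lactone (C6/C7) and trans-acetonide (C8/C9), welded together from L-tartrate by two decarboxylative radical couplings.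

Key step: step 11

Remark: C8 and C9 each pass through a dioxolanyl radical and are re-set trans to their ring neighbour, so the (4R,5R) L-tartrate acetonide 6 supplies the 8,9-diol with net retention at both carbons; 6 and the (S)-butenolide 13 are taken as commercial.

Step 1
Reactants: 1 prop-2-yn-1-ol; 2 bromoethene (vinyl bromide, THF solution)
Product: 3 pent-4-en-2-yn-1-ol
Conditions: Pd(PPh3)2Cl2 (2 mol%), CuI (4 mol%), i-Pr2NH, THF, 0 °C to rt
Reagents that add atoms: none
Why: Sonogashira coupling of the terminal alkyne with the alkenyl bromide should give the conjugated enynol that already holds C14, C10, C1, C2 and C3; no stereocentre is formed.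

Step 2
Reactants: 3 pent-4-en-2-yn-1-ol
Product: 4 (2Z)-2-(tributylstannyl)penta-2,4-dien-1-ol (tin on C10, cis to the vinyl group)
Conditions: Bu3SnH (1.1 equiv, slow addition), [Cp*RuCl]4 (1.5 mol%), CH2Cl2, rt
Reagents that add atoms: tributyltin hydride, CCCC[SnH](CCCC)CCCC
Why: Hydroxy-directed ruthenium-catalysed trans-hydrostannation of a propargylic alcohol should put tin on the alkyne carbon next to the carbinol (C10) and hydrogen anti to it on C1 while sparing the alkene, which sets the C1=C10 geometry (CH2OH trans to the vinyl group).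

Step 3
Reactants: 4 (2Z)-2-(tributylstannyl)penta-2,4-dien-1-ol
Product: 5 tert-butyl(diphenyl){[(2Z)-2-(tributylstannyl)penta-2,4-dien-1-yl]oxy}silane
Conditions: t-BuPh2SiCl, imidazole, CH2Cl2, 0 °C to rt
Reagents that add atoms: tert-butyl(chloro)diphenylsilane, CC(C)(C)[Si](Cl)(c1ccccc1)c1ccccc1
Why: Standard silylation protects the C14 hydroxyl as an acid- and base-stable TBDPS ether that should last until step 15; no stereocentre is touched.

Step 4
Reactants: 6 dimethyl (4R,5R)-2,2-dimethyl-1,3-dioxolane-4,5-dicarboxylate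
Product: 7 (4R,5R)-5-(methoxycarbonyl)-2,2-dimethyl-1,3-dioxolane-4-carboxylic acid
Conditions: KOH (1.0 equiv), MeOH, 0 °C to rt; then 1 M HCl to pH 3, 0 °C
Reagents that add atoms: potassium hydroxide, [K+].[OH-]
Why: Mono-saponification of the C2-symmetric diester (homotopic esters, and the potassium half-ester salt resists a second hydrolysis) should give the half-acid without touching the stereocentres.

Step 5
Reactants: 7 (4R,5R)-5-(methoxycarbonyl)-2,2-dimethyl-1,3-dioxolane-4-carboxylic acid; 5 the silylated dienylstannane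
Product: 11 methyl (4R,5S)-5-[(2Z)-1-{[tert-butyl(diphenyl)silyl]oxy}penta-2,4-dien-2-yl]-2,2-dimethyl-1,3-dioxolane-4-carboxylate, via NHPI ester 8 (not isolated), via dienyllithium 9 (not isolated), via dienylzinc chloride 10 (not isolated)
Conditions: 7, N-hydroxyphthalimide (NHPI), N,N'-diisopropylcarbodiimide (DIC), CH2Cl2, rt, then concentrate; separately 5, MeLi, THF, −78 °C, then ZnCl2, −78 °C to rt; combine with Ni(acac)2 (10 mol%), 2,2'-bipyridine (10 mol%), THF/DMF, rt
Reagents that add atoms: none
Why: Nickel-catalysed decarboxylative alkenylation (Negishi-type coupling of a redox-active ester with an alkenylzinc reagent) forms C9–C10, the C9 dioxolanyl radical being captured anti to the neighbouring CO2Me group to give the trans-acetonide (C9 set by substrate control from C8), while the alkenyl geometry is carried from tin through lithium and zinc with retention.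

Step 6
Reactants: 11 the methyl ester from step 5
Product: 12 (4R,5S)-5-[(2Z)-1-{[tert-butyl(diphenyl)silyl]oxy}penta-2,4-dien-2-yl]-2,2-dimethyl-1,3-dioxolane-4-carboxylic acid
Conditions: LiOH·H2O, THF/H2O, 0 °C; then 1 M HCl to pH 3, 0 °C
Reagents that add atoms: lithium hydroxide, [Li+].[OH-]
Why: Saponification frees the acid for the second radical coupling, and any epimerisation at C8 is harmless because this centre becomes a radical in step 8.

Step 7
Reactants: 13 (5S)-5-(hydroxymethyl)furan-2(5H)-one
Product: 14 (5S)-5-{[(triethylsilyl)oxy]methyl}furan-2(5H)-one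
Conditions: Et3SiCl, imidazole, CH2Cl2, 0 °C
Reagents that add atoms: chlorotriethylsilane, CC[Si](Cl)(CC)CC
Why: Silylation turns the C5 hydroxyl into a bulky triethylsilyl ether that shields one face of the butenolide and can later be oxidised directly; the bought C6 stereocentre is untouched.

Step 8
Reactants: 12 the dienyl dioxolane acid; 14 the silylated butenolide
Product: 16 (4S,5S)-4-{(4S,5S)-5-[(2Z)-1-{[tert-butyl(diphenyl)silyl]oxy}penta-2,4-dien-2-yl]-2,2-dimethyl-1,3-dioxolan-4-yl}-5-{[(triethylsilyl)oxy]methyl}dihydrofuran-2(3H)-one, via NHPI ester 15 (not isolated)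
Conditions: 12, NHPI, DIC, CH2Cl2, rt, then concentrate; 14 (2 equiv), Ni(ClO4)2·6H2O (20 mol%), Zn dust (2 equiv), LiCl (3 equiv), MeCN, rt
Reagents that add atoms: none
Why: Nickel-catalysed decarboxylative Giese reaction in which the C8 dioxolanyl radical should add to the β-carbon (C7) of the butenolide anti to the C6 CH2OSiEt3 group (trans-lactone) and itself bond anti to the C9 dienyl group (trans-acetonide), so C7 and C8 are both set by substrate control from C6 and C9.

Step 9
Reactants: 16 the lactone from step 8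
Product: 17 lactone aldehyde (16 with CHO in place of CH2OSiEt3; C5 is the formyl carbon; stereocentres unchanged)
Conditions: (COCl)2, DMSO, CH2Cl2, −78 to −40 °C; then Et3N, −78 to 0 °C
Reagents that add atoms: none
Why: Under Swern conditions a primary triethylsilyl ether is cleaved by the chlorosulfonium reagent and the alkoxysulfonium ion collapses to the aldehyde (direct Swern oxidation of a primary TES ether), while the TBDPS ether and the acetonide should survive and C6 is kept by working cold.

Step 10
Reactants: 17 the lactone aldehyde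
Product: 18 (Z)-alkenyl iodide (17 with (Z)-CH=C(I)CH3 in place of CHO; iodine on C4 cis to C6)
Conditions: EtPPh3I, n-BuLi, THF, rt; I2, −78 °C; NaN(SiMe3)2, −20 °C; then 17, −78 to −20 °C
Reagents that add atoms: ethyltriphenylphosphonium iodide, CC[P+](c1ccccc1)(c1ccccc1)c1ccccc1.[I-]; iodine, II
Why: Stork–Zhao-type Wittig olefination with the α-iodo ylide made in the flask should give the (Z)-2-iodoalkene under kinetic control, placing iodine (the future site of C3) cis to C6 and the C15 methyl trans to it.

Step 11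
Reactants: 18 the (Z)-alkenyl iodide carrying the terminal diene
Product: 20 macrocyclic lactone acetonide (ten-membered ring closed), via alkyl-9-BBN borane 19 (not isolated)
Conditions: 9-BBN (1.5 equiv), THF, 0 °C to rt; then slow addition (syringe pump) to Pd(dppf)Cl2·CH2Cl2 (20 mol%), AsPh3 (20 mol%), Cs2CO3 (3 equiv), DMF/THF/H2O, 1 mM, rt to 45 °C
Reagents that add atoms: none
Why: 9-BBN adds across the terminal C2=C3 bond of the diene with boron on the unhindered C3 (anti-Markovnikov; the trisubstituted C1=C10 olefin and the iodoalkene are left), giving a primary homoallylic borane; zerovalent palladium then inserts into the C4–I bond with retention, the carbonate-activated borane hands its primary alkyl group to palladium, and reductive elimination forms the C3–C4 bond. The closest known reaction type is the intramolecular B-alkyl Suzuki–Miyaura macrocyclisation of ω-borylalkyl alkenyl iodides. The only ring closed is the ten-membered carbocycle C1–C10, formed end to end by C(sp3)–C(sp2) reductive elimination from an eleven-membered palladacycle. No stereocentre is created; the C4=C5 geometry (C3 cis to C6, methyl trans) follows from stereoretentive coupling of the (Z)-iodide, and C1=C10 is untouched. The step needs cyclisation to outrun oligomerisation, protodeboronation and β-hydride elimination, which high dilution with slow addition and the four turn elements already in the chain (Z-iodoalkene, trans-lactone, trans-dioxolane, C1=C10 olefin with C2 cis to C9) should secure by holding C3 near C4.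

Step 12
Reactants: 20 the macrocyclic lactone acetonide
Product: 23 α-methylene lactone acetonide, via Mannich base 21 (not isolated), via methiodide 22 (not isolated)
Conditions: LiN(i-Pr)2, THF, −78 °C; Me2N=CH2 I (Eschenmoser's salt), −78 °C to rt; then MeI, MeOH, rt; then aq. NaHCO3, CH2Cl2, rt
Reagents that add atoms: N,N-dimethylmethyleneiminium iodide (Eschenmoser's salt), C=[N+](C)C.[I-]
Why: Eschenmoser methylenation, in which the lactone enolate (C11 is the only acidic position) undergoes a Mannich reaction and the quaternised amine is eliminated to the exocyclic C11=C13 olefin, so the transient C11 stereocentre does not matter.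

Step 13
Reactants: 23 the α-methylene lactone acetonide
Product: 24 8,9-diol
Conditions: AcOH/H2O (4:1), 50 °C
Reagents that add atoms: none
Why: Mild acid-catalysed hydrolysis of the isopropylidene ketal should free the diol while the TBDPS ether and the α-methylene lactone survive aqueous acetic acid, and C8 and C9 are untouched because only bonds to the ketal carbon break.

Step 14
Reactants: 24 the 8,9-diol
Product: 25 8,9-bis(isobutyrate)
Conditions: (i-PrCO)2O, Et3N, DMAP (cat.), CH2Cl2, 0 °C to rt
Reagents that add atoms: isobutyric anhydride, CC(C)C(=O)OC(=O)C(C)C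
Why: DMAP-catalysed acylation of both secondary alcohols installs the two isobutyrates with retention at C8 and C9, and fast acylation should forestall migration of the lactone from O6 to O8.

Step 15
Reactants: 25 the 8,9-bis(isobutyrate)
Product: 26 C14 allylic alcohol
Conditions: HF·pyridine, pyridine, THF, 0 °C to rt
Reagents that add atoms: none
Why: Buffered fluoride cleaves the primary TBDPS ether (fluoride-driven desilylation) under weakly acidic conditions that should spare the esters and the α-methylene lactone and should not trigger acyl migration from O9 to O14.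

Step 16
Reactants: 26 the C14 allylic alcohol
Product: 27 the target, (6R,7S,8S,9S)-8,9-bis(isobutyryloxy)-14-oxogermacra-1(10)E,4Z,11(13)-trien-6,12-olide
Conditions: MnO2 (activated, excess), CH2Cl2, rt
Reagents that add atoms: none
Why: MnO2 oxidises the primary allylic alcohol chemoselectively to the conjugated aldehyde under neutral conditions, leaving the C1=C10 geometry (CHO trans to C2, the thermodynamically preferred arrangement) and all stereocentres as they are.

**Compound list**

1 | prop-2-yn-1-ol (propargyl alcohol) | C#CCO | starting material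
2 | bromoethene (vinyl bromide) | C=CBr | starting material
3 | pent-4-en-2-yn-1-ol | C=CC#CCO | intermediate
4 | (2Z)-2-(tributylstannyl)penta-2,4-dien-1-ol | C=C/C=C(/CO)[Sn](CCCC)(CCCC)CCCC | intermediate
5 | tert-butyl(diphenyl){[(2Z)-2-(tributylstannyl)penta-2,4-dien-1-yl]oxy}silane | C=C/C=C(/CO[Si](c1ccccc1)(c1ccccc1)C(C)(C)C)[Sn](CCCC)(CCCC)CCCC | intermediate
6 | dimethyl (4R,5R)-2,2-dimethyl-1,3-dioxolane-4,5-dicarboxylate (L-tartrate acetonide) | COC(=O)[C@@H]1OC(C)(C)O[C@H]1C(=O)OC | starting material
7 | (4R,5R)-5-(methoxycarbonyl)-2,2-dimethyl-1,3-dioxolane-4-carboxylic acid | COC(=O)[C@@H]1OC(C)(C)O[C@H]1C(=O)O | intermediate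
8 | N-hydroxyphthalimide ester of 7 | COC(=O)[C@@H]1OC(C)(C)O[C@H]1C(=O)ON2C(=O)c3ccccc3C2=O | intermediate
9 | dienyllithium from 5 (lithium in place of tin, geometry retained) | C=C/C=C(/CO[Si](c1ccccc1)(c1ccccc1)C(C)(C)C)[Li] | intermediate
10 | dienylzinc chloride from 9 (geometry retained) | C=C/C=C(/CO[Si](c1ccccc1)(c1ccccc1)C(C)(C)C)[Zn]Cl | intermediate
11 | methyl (4R,5S)-5-[(2Z)-1-{[tert-butyl(diphenyl)silyl]oxy}penta-2,4-dien-2-yl]-2,2-dimethyl-1,3-dioxolane-4-carboxylate (trans-dioxolane; ring carbon cis to the vinyl group) | COC(=O)[C@@H]1OC(C)(C)O[C@H]1/C(CO[Si](c2ccccc2)(c2ccccc2)C(C)(C)C)=C\C=C | intermediate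
12 | (4R,5S)-5-[(2Z)-1-{[tert-butyl(diphenyl)silyl]oxy}penta-2,4-dien-2-yl]-2,2-dimethyl-1,3-dioxolane-4-carboxylic acid | OC(=O)[C@@H]1OC(C)(C)O[C@H]1/C(CO[Si](c2ccccc2)(c2ccccc2)C(C)(C)C)=C\C=C | intermediate
13 | (5S)-5-(hydroxymethyl)furan-2(5H)-one | O=C1C=C[C@@H](CO)O1 | starting material
14 | (5S)-5-{[(triethylsilyl)oxy]methyl}furan-2(5H)-one | O=C1C=C[C@@H](CO[Si](CC)(CC)CC)O1 | intermediate
15 | N-hydroxyphthalimide ester of 12 | O=C(ON1C(=O)c2ccccc2C1=O)[C@@H]3OC(C)(C)O[C@H]3/C(CO[Si](c4ccccc4)(c4ccccc4)C(C)(C)C)=C\C=C | intermediate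
16 | (4S,5S)-4-{(4S,5S)-5-[(2Z)-1-{[tert-butyl(diphenyl)silyl]oxy}penta-2,4-dien-2-yl]-2,2-dimethyl-1,3-dioxolan-4-yl}-5-{[(triethylsilyl)oxy]methyl}dihydrofuran-2(3H)-one (trans-lactone, trans-dioxolane) | O=C1C[C@H]([C@@H]2OC(C)(C)O[C@H]2/C(CO[Si](c3ccccc3)(c3ccccc3)C(C)(C)C)=C\C=C)[C@@H](CO[Si](CC)(CC)CC)O1 | intermediate
17 | lactone aldehyde: 16 with CHO in place of CH2OSiEt3, stereocentres unchanged | O=C1C[C@H]([C@@H]2OC(C)(C)O[C@H]2/C(CO[Si](c3ccccc3)(c3ccccc3)C(C)(C)C)=C\C=C)[C@@H](C=O)O1 | intermediate
18 | (Z)-alkenyl iodide: 17 with (Z)-CH=C(I)CH3 in place of CHO (iodine cis to C6) | O=C1C[C@H]([C@@H]2OC(C)(C)O[C@H]2/C(CO[Si](c3ccccc3)(c3ccccc3)C(C)(C)C)=C\C=C)[C@@H](/C=C(/C)I)O1 | intermediate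
19 | alkyl-9-BBN borane: 18 with CH2CH2–B(9-BBN) in place of the terminal vinyl group (boron on C3) | O=C1C[C@H]([C@@H]2OC(C)(C)O[C@H]2/C(CO[Si](c3ccccc3)(c3ccccc3)C(C)(C)C)=C\CCB5C6CCCC5CCC6)[C@@H](/C=C(/C)I)O1 | intermediate
20 | macrocyclic lactone acetonide, (6R,7S,8S,9S): ten-membered ring with cis C1=C10 and C4=C5 ring olefins, trans-fused 6,12-γ-lactone (C11 = CH2), 8,9-trans-O-isopropylidene, CH2OTBDPS on C10, CH3 on C4 | C1C(=O)O[C@@H]2/C=C(/C)CC/C=C(/CO[Si](c3ccccc3)(c3ccccc3)C(C)(C)C)[C@@H]4OC(C)(C)O[C@H]4[C@@H]12 | intermediate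
21 | Mannich base: 20 with CH2NMe2 on C11 (C11 epimers) | CN(C)CC1C(=O)O[C@@H]2/C=C(/C)CC/C=C(/CO[Si](c3ccccc3)(c3ccccc3)C(C)(C)C)[C@@H]4OC(C)(C)O[C@H]4[C@@H]12 | intermediate
22 | methiodide of 21 (trimethylammonium iodide) | C[N+](C)(C)CC1C(=O)O[C@@H]2/C=C(/C)CC/C=C(/CO[Si](c3ccccc3)(c3ccccc3)C(C)(C)C)[C@@H]4OC(C)(C)O[C@H]4[C@@H]12.[I-] | intermediate
23 | α-methylene lactone acetonide: 20 with exocyclic C11=C13H2 | C=C1C(=O)O[C@@H]2/C=C(/C)CC/C=C(/CO[Si](c3ccccc3)(c3ccccc3)C(C)(C)C)[C@@H]4OC(C)(C)O[C@H]4[C@@H]12 | intermediate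
24 | 8,9-diol: 23 without the isopropylidene group (8β-OH, 9α-OH) | C=C1C(=O)O[C@@H]2/C=C(/C)CC/C=C(/CO[Si](c3ccccc3)(c3ccccc3)C(C)(C)C)[C@H](O)[C@@H](O)[C@@H]12 | intermediate
25 | 8,9-bis(isobutyrate) of 24 | C=C1C(=O)O[C@@H]2/C=C(/C)CC/C=C(/CO[Si](c3ccccc3)(c3ccccc3)C(C)(C)C)[C@H](OC(=O)C(C)C)[C@@H](OC(=O)C(C)C)[C@@H]12 | intermediate
26 | C14 allylic alcohol: 25 with CH2OH on C10 | C=C1C(=O)O[C@@H]2/C=C(/C)CC/C=C(/CO)[C@H](OC(=O)C(C)C)[C@@H](OC(=O)C(C)C)[C@@H]12 | intermediate
27 | (6R,7S,8S,9S)-8,9-bis(isobutyryloxy)-14-oxogermacra-1(10)E,4Z,11(13)-trien-6,12-olide | C=C1C(=O)O[C@@H]2/C=C(/C)CC/C=C(/C=O)[C@H](OC(=O)C(C)C)[C@@H](OC(=O)C(C)C)[C@@H]12 | target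

**Step count.** Total: 16 steps. Longest linear sequence: 14 steps (steps 1–3, 5, 6 and 8–16, from prop-2-yn-1-ol).

**Steps most likely to fail**

Step 11. Intermolecular coupling to oligomers, protodeboronation or β-hydride elimination of the alkylpalladium species may outrun closure of the ten-membered ring, and aqueous carbonate may open the lactone. The fallback keeps the same bond but closes it base-free through zinc (Negishi coupling). It sets out from 18: hydroboration with 9-BBN and oxidation with NaBO3·4H2O would give the C3 primary alcohol F1; Appel iodination (I2, PPh3, imidazole) the primary iodide F2; LiCl-promoted insertion of Zn dust into the alkyl iodide at rt (the alkenyl iodide should insert far more slowly) the alkylzinc iodide F3; slow addition of F3 to Pd2(dba)3/SPhos in THF/NMP at high dilution should close the ring. The route is rejoined at 20.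

Step 8. The hindered C8 radical may be reduced, or may add to the diene of a second molecule, faster than it adds to the β,γ-disubstituted butenolide, and the anti selectivity at C8 may erode. The fallback reverses the order of the two decarboxylative couplings, so that the Giese radical carries only an ester. It sets out from 8 (made from 7 as in step 5) and 14: nickel-catalysed Giese addition (Ni(ClO4)2·6H2O, Zn dust, LiCl, MeCN) would give the lactone methyl ester F4; chemoselective ester cleavage with Me3SnOH (1,2-dichloroethane, 70 °C) the lactone acid F5; NHPI and DIC the NHPI ester F6; coupling of F6 with dienylzinc chloride 10 under Ni(acac)2/2,2'-bipyridine should then install the dienyl group anti to the now bulky lactone substituent. The route is rejoined at 16.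

Step 10. The basic ylide may enolise and epimerise the α-acyloxy aldehyde at C6, the Z selectivity may be poor, and iodine may be lost to give the plain propenyl compound. The fallback builds the halo-olefin in two stereodefined stages and carries a bromide into the ring closure. It sets out from 17: dibromo-olefination (CBr4, PPh3, Zn dust, CH2Cl2; Corey–Fuchs first stage) would give the 1,1-dibromoalkene F7; palladium-catalysed trans-selective mono-methylation (MeZnCl, Pd(DPEphos)Cl2, THF) replaces the bromine trans to C6 and should give the (Z)-bromoalkene F8 (bromine cis to C6); hydroboration of F8 with 9-BBN to the borane F9 and the ring closure under the conditions of step 11 follow. The route is rejoined at 20.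

**Further compounds**

F1 | step 11 | C3 primary alcohol: 18 with CH2CH2OH in place of the terminal vinyl group | O=C1C[C@H]([C@@H]2OC(C)(C)O[C@H]2/C(CO[Si](c3ccccc3)(c3ccccc3)C(C)(C)C)=C\CCO)[C@@H](/C=C(/C)I)O1
F2 | step 11 | C3 primary iodide from F1 | O=C1C[C@H]([C@@H]2OC(C)(C)O[C@H]2/C(CO[Si](c3ccccc3)(c3ccccc3)C(C)(C)C)=C\CCI)[C@@H](/C=C(/C)I)O1
F3 | step 11 | alkylzinc iodide from F2 (zinc on C3) | O=C1C[C@H]([C@@H]2OC(C)(C)O[C@H]2/C(CO[Si](c3ccccc3)(c3ccccc3)C(C)(C)C)=C\CC[Zn]I)[C@@H](/C=C(/C)I)O1
F4 | step 8 | lactone methyl ester: trans-lactone of 14 carrying at C7 the trans-5-(methoxycarbonyl)-2,2-dimethyl-1,3-dioxolan-4-yl group | O=C1C[C@H]([C@@H]2OC(C)(C)O[C@H]2C(=O)OC)[C@@H](CO[Si](CC)(CC)CC)O1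
F5 | step 8 | lactone acid from F4 | O=C1C[C@H]([C@@H]2OC(C)(C)O[C@H]2C(=O)O)[C@@H](CO[Si](CC)(CC)CC)O1
F6 | step 8 | N-hydroxyphthalimide ester of F5 | O=C1C[C@H]([C@@H]2OC(C)(C)O[C@H]2C(=O)ON4C(=O)c3ccccc3C4=O)[C@@H](CO[Si](CC)(CC)CC)O1
F7 | step 10 | 1,1-dibromoalkene: 17 with CH=CBr2 in place of CHO | O=C1C[C@H]([C@@H]2OC(C)(C)O[C@H]2/C(CO[Si](c3ccccc3)(c3ccccc3)C(C)(C)C)=C\C=C)[C@@H](C=C(Br)Br)O1
F8 | step 10 | (Z)-bromoalkene: bromo analogue of 18 (bromine cis to C6) | O=C1C[C@H]([C@@H]2OC(C)(C)O[C@H]2/C(CO[Si](c3ccccc3)(c3ccccc3)C(C)(C)C)=C\C=C)[C@@H](/C=C(/C)Br)O1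
F9 | step 10 | alkyl-9-BBN borane from F8 (bromo analogue of 19) | O=C1C[C@H]([C@@H]2OC(C)(C)O[C@H]2/C(CO[Si](c3ccccc3)(c3ccccc3)C(C)(C)C)=C\CCB5C6CCCC5CCC6)[C@@H](/C=C(/C)Br)O1
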